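**Retrosynthetic overview**
- The structure rests on one feature: O1 of ring C lies between C8a of ring A and the unsubstituted C2–H. Removing O1 therefore leaves an aryl–CHO bond, and ring A then needs only the C7 and C8 oxygens of a catechol.
- The prenyl ether is cut first, back to the free C7 phenol, which is carried as a benzyl ether through the oxidation (a prenyl alkene would be epoxidised by the peracid).
- Ring C, the only ring made (rings A and B are bought), is opened at C2–C3 to an aryl formate, which closes by intramolecular C-formylation of the benzylic methylene and dehydration.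
- The aryl formate comes from an ortho-acyl benzaldehyde by Baeyer–Villiger insertion of O1 into the C8a–CHO bond, the formyl carbon staying in place as C2.
- The keto aldehyde comes from a brominated, acetal-masked 3-benzyloxy-2-methoxybenzaldehyde (from 2,3-dihydroxybenzaldehyde) and the N-methoxy-N-methylamide of 4-methoxyphenylacetic acid (C4–C4a bond).

Key step: step 7

Remark: the target has no stereocentre and no stereodefined double bond, so no stereocontrol is needed; hemiacetal 17 forms as a mixture of racemic diastereomers that converge on dehydration.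

**Route**

Step 1
Reactants: 1 4-methoxyphenylacetic acid
Product: 3 N-methoxy-2-(4-methoxyphenyl)-N-methylacetamide, via acyl imidazolide 2 (not isolated)
Conditions: CDI (1.1 equiv), CH2Cl2, rt; then MeNH(OMe)·HCl (1.2 equiv), rt
Reagents that add atoms: N,O-dimethylhydroxylamine hydrochloride, CNOC.Cl; 1,1'-carbonyldiimidazole (CDI), O=C(n1ccnc1)n1ccnc1 (imidazole ring of 2 only)
Why: Activation of the acid as its acyl imidazolide followed by aminolysis is a standard amide coupling (Weinreb amide formation), and the liberated imidazole serves as the base for the amine salt.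

Step 2
Reactants: 4 2,3-dihydroxybenzaldehyde; 5 benzyl bromide
Product: 7 3-(benzyloxy)-2-hydroxybenzaldehyde, via disodium dianion 6 (not isolated)
Conditions: NaH (2.2 equiv), DMSO–THF, 0 °C to rt; 5 (1.0 equiv), rt; aq. HCl quench
Reagents that add atoms: NaH, [Na+].[H-] (sodium counter-ions of 6 only)
Why: In the dianion the C3 phenoxide is the more nucleophilic oxygen, because the C2 phenoxide is delocalised into and sodium-chelated by the ortho formyl group, so one equivalent of benzyl bromide should alkylate O3 selectively (Williamson ether synthesis on a dianion).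

Step 3
Reactants: 7 3-(benzyloxy)-2-hydroxybenzaldehyde
Product: 8 3-(benzyloxy)-2-methoxybenzaldehyde
Conditions: MeI (1.5 equiv), K2CO3, DMF, rt
Reagents that add atoms: iodomethane, CI
Why: Williamson methylation of the remaining hydrogen-bonded phenol is routine and leaves the aldehyde and the benzyl ether untouched.

Step 4
Reactants: 8 3-(benzyloxy)-2-methoxybenzaldehyde
Product: 9 3-(benzyloxy)-6-bromo-2-methoxybenzaldehyde
Conditions: NBS (1.05 equiv), DMF, rt, dark
Reagents that add atoms: N-bromosuccinimide, O=C1CCC(=O)N1Br
Why: Electrophilic aromatic bromination should go para to the coplanar C3 benzyloxy group (C6), because the doubly flanked C2 methoxy group is twisted out of conjugation and directs only weakly to C5; this is the regiochemistry known for 2,3-dimethoxybenzaldehyde under the same conditions.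

Step 5
Reactants: 9 3-(benzyloxy)-6-bromo-2-methoxybenzaldehyde
Product: 10 1-(benzyloxy)-4-bromo-3-(dimethoxymethyl)-2-methoxybenzene
Conditions: HC(OMe)3 (3 equiv), MeOH, TsOH·H2O (cat.), reflux; Et3N quench
Reagents that add atoms: trimethyl orthoformate, COC(OC)OC; methanol, CO
Why: Acid-catalysed acetalisation, driven by the orthoformate as water scavenger, masks the aldehyde against the organolithium of the next step, and a dimethyl acetal is chosen because dilute acid removes it again during work-up.

Step 6
Reactants: 10 1-(benzyloxy)-4-bromo-3-(dimethoxymethyl)-2-methoxybenzene; 3 N-methoxy-2-(4-methoxyphenyl)-N-methylacetamide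
Product: 14 3-(benzyloxy)-2-methoxy-6-[(4-methoxyphenyl)acetyl]benzaldehyde, via aryllithium 11 (not isolated), via lithium hemiaminal alkoxide 12 (not isolated), via acetal ketone 13 (not isolated)
Conditions: n-BuLi (1.05 equiv), THF, −78 °C; 3 (1.1 equiv), −78 to −20 °C; then 2 M HCl, THF, rt
Reagents that add atoms: water, O (oxygen of the released formyl group); n-butyllithium, [Li]CCCC (lithium of 11 and 12 only)
Why: Bromine–lithium exchange at −78 °C outruns attack on the acetal or the benzyl ether, the aryllithium adds to the N-methoxy-N-methylamide to give a chelated adduct that cannot add a second time (Weinreb ketone synthesis), and the acidic quench releases the ketone and hydrolyses the dimethyl acetal in one operation.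

Step 7
Reactants: 14 3-(benzyloxy)-2-methoxy-6-[(4-methoxyphenyl)acetyl]benzaldehyde
Product: 16 3-(benzyloxy)-2-methoxy-6-[(4-methoxyphenyl)acetyl]phenyl formate, via peroxy hemiacetal 15 (not isolated)
Conditions: mCPBA (1.3 equiv), CH2Cl2, 0 °C to rt, no added base; brief cold aq. Na2S2O3 then NaHCO3 wash
Reagents that add atoms: 3-chloroperbenzoic acid (mCPBA), OOC(=O)c1cccc(Cl)c1
Why: The peracid adds to the formyl carbon, the more electrophilic of the two carbonyl groups, to give peroxy hemiacetal 15; the aryl carbon (C8a of the target) then shifts from carbon to the proximal peroxide oxygen, antiperiplanar to the breaking O–O bond, as 3-chlorobenzoate leaves, which forms O1–C8a while O1 stays bonded to the former formyl carbon (C2). The closest known reaction is the Dakin-type Baeyer–Villiger oxidation of ortho- and para-alkoxybenzaldehydes to aryl formates with mCPBA. No ring is closed and no stereocentre is formed. Two selectivities are needed: aldehyde over ketone, which the conjugated aryl benzyl ketone's low reactivity toward peracid in the absence of strong acid should secure, and aryl over hydride migration, which the lone pairs of the ortho methoxy oxygen (C8) and the relief of crowding at a di-ortho-substituted ring should favour. The ortho acyl group lowers the migratory aptitude of the ring, so hydride shift to the benzoic acid is the main failure mode, and the weakly acidic medium is kept because acid assists the aryl shift. Base is excluded until the acid has been washed out, so that neither the keto aldehyde (aldol closure to an indanone, a 5-enolendo-exo-trig process that is also geometrically disfavoured) nor the new formate is exposed to enolising conditions.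

Step 8
Reactants: 16 3-(benzyloxy)-2-methoxy-6-[(4-methoxyphenyl)acetyl]phenyl formate
Product: 18 7-(benzyloxy)-8-methoxy-3-(4-methoxyphenyl)-4H-chromen-4-one, via 2-hydroxyisoflavanone 17 (not isolated)
Conditions: DBU (1.1 equiv), dry THF, 0 °C to rt; then TsOH·H2O (1.5 equiv), 50 °C
Reagents that add atoms: none
Why: The benzylic methylene, acidified by the ketone and the anisyl ring, is enolised by DBU and attacks the neighbouring formate carbonyl through a six-membered transition state (intramolecular Claisen condensation of the Baker–Venkataraman type, 6-enolendo-exo-trig) to give hemiacetal 17, which loses water under acid to give the conjugated chromen-4-one.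

Step 9
Reactants: 18 7-(benzyloxy)-8-methoxy-3-(4-methoxyphenyl)-4H-chromen-4-one
Product: 19 7-hydroxy-8-methoxy-3-(4-methoxyphenyl)-4H-chromen-4-one
Conditions: H2 (1 atm), 10% Pd/C, EtOAc–MeOH, rt, stopped at full conversion
Reagents that add atoms: none
Why: Catalytic hydrogenolysis of the benzyl aryl ether over Pd/C is faster at one atmosphere than reduction of the vinylogous-ester C2=C3 bond, so the C7 phenol should be freed without touching ring C or the methyl ethers.

Step 10
Reactants: 19 7-hydroxy-8-methoxy-3-(4-methoxyphenyl)-4H-chromen-4-one; 20 prenyl bromide (1-bromo-3-methylbut-2-ene)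
Product: 21 8-methoxy-3-(4-methoxyphenyl)-7-[(3-methylbut-2-en-1-yl)oxy]-4H-chromen-4-one
Conditions: 20 (1.2 equiv), K2CO3, acetone, reflux
Reagents that add atoms: none
Why: Williamson ether synthesis: the acidic C7 phenol, conjugated with the C4 carbonyl, is deprotonated by K2CO3 and alkylated on oxygen by the primary allylic bromide in an SN2 reaction, and no oxidant follows that could attack the trisubstituted alkene.

**Compound list**
1 | 4-methoxyphenylacetic acid | COc1ccc(CC(=O)O)cc1 | starting material
2 | 1-(1H-imidazol-1-yl)-2-(4-methoxyphenyl)ethan-1-one (acyl imidazolide, not isolated) | COc1ccc(CC(=O)n2ccnc2)cc1 | intermediate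
3 | N-methoxy-2-(4-methoxyphenyl)-N-methylacetamide | COc1ccc(CC(=O)N(C)OC)cc1 | intermediate
4 | 2,3-dihydroxybenzaldehyde | O=Cc1cccc(O)c1O | starting material
5 | benzyl bromide | BrCc1ccccc1 | starting material
6 | disodium 3-formylbenzene-1,2-diolate (not isolated) | O=Cc1cccc([O-])c1[O-].[Na+].[Na+] | intermediate
7 | 3-(benzyloxy)-2-hydroxybenzaldehyde | O=Cc1cccc(OCc2ccccc2)c1O | intermediate
8 | 3-(benzyloxy)-2-methoxybenzaldehyde | COc1c(C=O)cccc1OCc1ccccc1 | intermediate
9 | 3-(benzyloxy)-6-bromo-2-methoxybenzaldehyde | COc1c(C=O)c(Br)ccc1OCc1ccccc1 | intermediate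
10 | 1-(benzyloxy)-4-bromo-3-(dimethoxymethyl)-2-methoxybenzene | COc1c(C(OC)OC)c(Br)ccc1OCc1ccccc1 | intermediate
11 | [4-(benzyloxy)-2-(dimethoxymethyl)-3-methoxyphenyl]lithium (not isolated) | COc1c(C(OC)OC)c([Li])ccc1OCc1ccccc1 | intermediate
12 | lithium 1-[4-(benzyloxy)-2-(dimethoxymethyl)-3-methoxyphenyl]-1-[methoxy(methyl)amino]-2-(4-methoxyphenyl)ethan-1-olate (not isolated) | COc1ccc(CC(O[Li])(N(C)OC)c2ccc(OCc3ccccc3)c(OC)c2C(OC)OC)cc1 | intermediate
13 | 1-[4-(benzyloxy)-2-(dimethoxymethyl)-3-methoxyphenyl]-2-(4-methoxyphenyl)ethan-1-one (not isolated) | COc1ccc(CC(=O)c2ccc(OCc3ccccc3)c(OC)c2C(OC)OC)cc1 | intermediate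
14 | 3-(benzyloxy)-2-methoxy-6-[(4-methoxyphenyl)acetyl]benzaldehyde | COc1ccc(CC(=O)c2ccc(OCc3ccccc3)c(OC)c2C=O)cc1 | intermediate
15 | {3-(benzyloxy)-2-methoxy-6-[(4-methoxyphenyl)acetyl]phenyl}(hydroxy)methyl 3-chlorobenzenecarboperoxoate (racemic, not isolated) | COc1ccc(CC(=O)c2ccc(OCc3ccccc3)c(OC)c2C(O)OOC(=O)c2cccc(Cl)c2)cc1 | intermediate
16 | 3-(benzyloxy)-2-methoxy-6-[(4-methoxyphenyl)acetyl]phenyl formate | COc1ccc(CC(=O)c2ccc(OCc3ccccc3)c(OC)c2OC=O)cc1 | intermediate
17 | 7-(benzyloxy)-2-hydroxy-8-methoxy-3-(4-methoxyphenyl)-2,3-dihydro-4H-chromen-4-one (diastereomer mixture, racemic, not isolated) | COc1ccc(C2C(O)Oc3c(OC)c(OCc4ccccc4)ccc3C2=O)cc1 | intermediate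
18 | 7-(benzyloxy)-8-methoxy-3-(4-methoxyphenyl)-4H-chromen-4-one | COc1ccc(-c2coc3c(OC)c(OCc4ccccc4)ccc3c2=O)cc1 | intermediate
19 | 7-hydroxy-8-methoxy-3-(4-methoxyphenyl)-4H-chromen-4-one | COc1ccc(-c2coc3c(OC)c(O)ccc3c2=O)cc1 | intermediate
20 | prenyl bromide (1-bromo-3-methylbut-2-ene) | CC(C)=CCBr | starting material
21 | 8-methoxy-3-(4-methoxyphenyl)-7-[(3-methylbut-2-en-1-yl)oxy]-4H-chromen-4-one | COc1ccc(-c2coc3c(OC)c(OCC=C(C)C)ccc3c2=O)cc1 | target

**Step count**
Total steps: 10. Longest linear sequence: 9 (steps 2 to 10, from 2,3-dihydroxybenzaldehyde); step 1 is a one-step side branch.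

**Steps most likely to fail**

1. Step 7 (Baeyer–Villiger oxidation). The ortho acyl group may lower the migratory aptitude of the ring so far that hydride migrates in the peroxy hemiacetal instead of the aryl carbon, or the peracid may be consumed at the ketone.
Fallback: the third ring-A oxygen is bought instead of made, and C2 is taken from DMF. The fallback sets out from compound 1, which is heated with commercial 2-methoxybenzene-1,3-diol in BF3·OEt2 at about 85 °C. Friedel–Crafts acylation of this symmetric phenol can give only one regioisomer, 1-(2,4-dihydroxy-3-methoxyphenyl)-2-(4-methoxyphenyl)ethan-1-one F1. Treatment of F1 with DMF and MsCl in BF3·OEt2 at about 70 °C (the established one-carbon ring closure of 2-hydroxydeoxybenzoins) should give the 7-hydroxyisoflavone directly. The route is rejoined at compound 19, and step 10 completes it.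

2. Step 6 (acylation of the aryllithium). Aryllithium 11 may deprotonate the acidic benzylic α-position of amide 3 instead of adding to its carbonyl group, which returns debrominated arene after work-up.
Fallback: the ketone is built in two stages so that the organolithium meets only a weakly acidic amide. The fallback sets out from compound 10. Bromine–lithium exchange as in step 6 and quenching of 11 with N-methoxy-N-methylacetamide, followed by a neutral NH4Cl work-up that keeps the acetal, should give 1-[4-(benzyloxy)-2-(dimethoxymethyl)-3-methoxyphenyl]ethan-1-one F2. Palladium-catalysed ketone α-arylation of F2 with 4-bromoanisole (Pd2(dba)3, Xantphos, NaOtBu, toluene, 80 °C) then installs the anisyl group. The route is rejoined at compound 13, which the aqueous HCl treatment of step 6 converts into 14.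

3. Step 8 (closure of ring C). The formyl group may be lost by attack of DBU or adventitious water at the very electrophilic formate carbonyl before the enolate carbon reaches it.
Fallback: the formyl carbon is given up and C2 is brought in by an amide acetal. The fallback sets out from compound 16, which is cleaved deliberately with Et3N in MeOH at 0 °C to 1-[4-(benzyloxy)-2-hydroxy-3-methoxyphenyl]-2-(4-methoxyphenyl)ethan-1-one F3. Heating F3 with N,N-dimethylformamide dimethyl acetal in toluene at 100 °C should give the enaminone 1-[4-(benzyloxy)-2-hydroxy-3-methoxyphenyl]-3-(dimethylamino)-2-(4-methoxyphenyl)prop-2-en-1-one F4 (not isolated, double-bond geometry irrelevant). F4 closes by attack of the phenol oxygen and loss of dimethylamine. The route is rejoined at compound 18.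

**Further compounds**
F1 | step 7 | 1-(2,4-dihydroxy-3-methoxyphenyl)-2-(4-methoxyphenyl)ethan-1-one | COc1ccc(CC(=O)c2ccc(O)c(OC)c2O)cc1
F2 | step 6 | 1-[4-(benzyloxy)-2-(dimethoxymethyl)-3-methoxyphenyl]ethan-1-one | CC(=O)c1ccc(OCc2ccccc2)c(OC)c1C(OC)OC
F3 | step 8 | 1-[4-(benzyloxy)-2-hydroxy-3-methoxyphenyl]-2-(4-methoxyphenyl)ethan-1-one | COc1ccc(CC(=O)c2ccc(OCc3ccccc3)c(OC)c2O)cc1
F4 | step 8 | 1-[4-(benzyloxy)-2-hydroxy-3-methoxyphenyl]-3-(dimethylamino)-2-(4-methoxyphenyl)prop-2-en-1-one | COc1ccc(C(=CN(C)C)C(=O)c2ccc(OCc3ccccc3)c(OC)c2O)cc1
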